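All constants are assumed; the rest is arithmetic.

Amounts open the reckoning: theta charges less partner, 6.00 mM, than substrate, 20 mM, so the balance to write is partner's.

| flask | substrate | partner | time |
|---|---|---|---|
| theta | 20 mM | 6.00 mM | 8.0 min |
| eta | 20 mM | 12.0 mM | 8.0 min |
| delta | 20 mM | 25.0 mM | 8.0 min |
| gamma | 20 mM | 50.0 mM | 8.0 min |
| beta | 20 mM | 100 mM | 8.0 min |

- share of target in all that became target or homo product or over-reaction product for theta, eta, delta, gamma, beta, in this order
- how that number moves from the first to the last of them (rises all the way / falls, then rises / rises, then falls / falls all the way / hardly changes)

- percentages count the substrate that a species holds: one homo product counts as two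
- for a step with 2 of a species take k times the square, and two of it per event
- "hardly changes" means that all values lie within two and a half points (for a concentration: within two and a half percent of the largest)
- run time (theta): 8.0 min

    partner → second intermediate (k1 = 0.0059 s⁻¹)
    2 open intermediate → homo product (k2 = 2.5 L mol⁻¹ s⁻¹)
    open intermediate + second intermediate → target (k3 = 6.0 L mol⁻¹ s⁻¹)
    substrate ⇌ open intermediate (K4 = 1.8, k4 = 0.018 s⁻¹)
    partner + target → over-reaction product (k5 = 0.57 L mol⁻¹ s⁻¹)

Each target holds one partner and each over-reaction product holds two, so in theta:

[partner] + [second intermediate] + [target] + 2[over-reaction product] = 6.00 mM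

With nothing in the other terms, target reaches 6.00 mM, or 30.0% of the substrate. That is the bound from above.

The mark from below needs the loss of target. Partner falls at least as fast as its own first-order step, so a target present from the start meets at most the over-reaction dose, the constant of over-reaction times the partner charge over the constant of partner's first-order step:

dose = 0.57 L mol⁻¹ s⁻¹ × 6.00 mM / 0.0059 s⁻¹ = 0.580

Such a target survives with a fraction s of at least exp(−dose) = 0.560. Partner's own step leaves at most 5.89% of it at 8.0 min, so the reckoning counts partner as spent; it also assumes that no second intermediate stands, which makes what follows an estimate and not a strict bound. The balance then gives: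

[target] = s × 6.00 mM / (2 − s)

This puts theta's lower mark at 11.7% of the substrate. To tighten it, a target born at partner's half-life, 1.96 min, is taken as typical; it meets at most half of the dose, so s = 0.748 is used and the estimate for target is 17.9% of the substrate. The share in the row divides by what has become product, not by the charge, so these marks apply to it only roughly.

The forecast gave 19%, 30%, 24%, 7% and 1.7%, shape rises, then falls, holding that, with little partner, “the supply of second intermediate is the bottleneck”, and its theta point lies below 30.0% and above 11.7%.

The simulation gives 19.3%, 28.8%, 31.2%, 17.3% and 3.19%, so the row rises, then falls. In theta, with dose 0.580, target stands at 18.4% of the substrate at 8.00 min, beside the estimated 17.9%. At 8.00 min in theta, partner still goes to second intermediate faster than into over-reaction product, by a factor 2.8. In eta the dose is 1.16, so s = 0.560 gives 23.3% of the substrate as target, and the eta flask holds 28.1% at 8.00 min.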